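**Plan**

- Ring numbering used throughout: C1 (C=O), C2=C3 (C2 carries CH2OH), C4 (quaternary: CH3 and 4-methylpent-3-enyl), C5 (enol-ester arm), C6 (2-oxopropyl), C7 (CH2). In this cycloheptenone the C4–C5 bond is allylic to C2=C3 and C5 bears a carbon that can be a carboxyl, which is the retron of an ester-enolate Claisen shift from an oxygen on C2.
- Cuts, latest first: enol-ester C–O (acid plus C5 ethynyl), C2–CH2OH (Stille), C4–C5 with C2=C3 traded for a C2–O bond (seven-membered lactone), the lactone C–O, C2–C3 (Z-alkenyl metal plus α-silyloxy aldehyde), C6–acetonyl (Michael addition), C6–C7 (epoxide alkynylation).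
- Forward: (R)-benzyl glycidyl ether and ethyl propiolate give a 6-substituted dihydropyranone (a temporary δ-lactone); trans Michael addition and ring opening give the C5–C6–C7–C1–C2 aldehyde; the Z-alkenyl iodide from carbocupration of propyne is added; the ε-lactone is closed and its Ireland–Claisen shift makes the only carbocycle; acid to alkyne, enone, iodination/Stille, ketal removal and Ru-catalysed acid addition finish.
- Stereochemistry: C1 (a spectator, later the ketone) comes from the glycidyl ether; it sets C6 through the trans-selective conjugate addition and C2 through Felkin–Anh addition; C2 and the Z alkene then set C5 and C4 in the tether-enforced boat; the Z enol ester comes from the Ru catalyst.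

Key step: step 14

Assumption: C1 is oxidised to the ketone in step 19, but it is carried as a single R epimer because it relays chirality to C6 and C2 and sits pseudo-equatorially in the rearrangement.

**Route**

Step 1
Reactants: 1 (R)-benzyl glycidyl ether; 2 ethyl propiolate
Product: 4 ethyl (5R)-6-(benzyloxy)-5-hydroxyhex-2-ynoate, via lithium ethyl propiolate 3 (not isolated)
Conditions: 2, n-BuLi, THF, −78 °C; BF3·OEt2; then 1, −78 °C
Reagents that add atoms: none
Why: BF3-assisted SN2 opening of the terminal epoxide carbon by the lithium acetylide (epoxide alkynylation) forms C6–C7 and leaves the carbinol centre of the glycidyl ether untouched, so future C1 is fixed as R from the chiral pool.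

Step 2
Reactants: 4 ethyl (5R)-6-(benzyloxy)-5-hydroxyhex-2-ynoate
Product: 6 (6R)-6-[(benzyloxy)methyl]-5,6-dihydro-2H-pyran-2-one, via Z-hydroxy enoate 5 (not isolated)
Conditions: H2 (1 atm), Pd/CaCO3 poisoned with Pb(OAc)2 (Lindlar), quinoline, EtOAc, rt; then TsOH (cat.), toluene, 60 °C
Reagents that add atoms: none
Why: Lindlar semihydrogenation should give the Z-enoate, whose cis geometry lets the δ-hydroxyl lactonise under acid catalysis (6-exo-trig acyl substitution) while the benzyl ether survives.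

Step 3
Reactants: 6 (6R)-6-[(benzyloxy)methyl]-5,6-dihydro-2H-pyran-2-one; 7 tert-butyl acetoacetate
Product: 8 tert-butyl 2-[(2R,4S)-2-[(benzyloxy)methyl]-6-oxooxan-4-yl]-3-oxobutanoate (both epimers at the acetoacetate carbon)
Conditions: DBU (0.2 equiv), THF, 0 °C → rt
Reagents that add atoms: none
Why: Base-catalysed Michael addition of the β-keto ester enolate should occur by axial attack on the half-chair lactone anti to the pseudo-equatorial 6-substituent, the familiar trans-4,6 preference, which sets future C6 (the acetoacetate carbon is erased in step 4).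

Step 4
Reactants: 8 tert-butyl 2-[(2R,4S)-2-[(benzyloxy)methyl]-6-oxooxan-4-yl]-3-oxobutanoate
Product: 10 (4R,6R)-6-[(benzyloxy)methyl]-4-(2-oxopropyl)oxan-2-one, via β-keto acid 9 (not isolated)
Conditions: CF3CO2H, CH2Cl2, rt; evaporate; toluene, 90 °C
Reagents that add atoms: none
Why: Acidolysis of the tert-butyl ester and thermal decarboxylation of the β-keto acid leave the 2-oxopropyl arm without any base, so the lactone and both stereocentres should stay intact.

Step 5
Reactants: 10 (4R,6R)-6-[(benzyloxy)methyl]-4-(2-oxopropyl)oxan-2-one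
Product: 11 (4R,6R)-6-[(benzyloxy)methyl]-4-[(2-methyl-1,3-dioxolan-2-yl)methyl]oxan-2-one
Conditions: Me3SiOCH2CH2OSiMe3, Me3SiOTf (cat.), CH2Cl2, −78 → −20 °C
Reagents that add atoms: 1,2-bis(trimethylsilyloxy)ethane, C[Si](C)(C)OCCO[Si](C)(C)C
Why: Me3SiOTf-catalysed silyl-transfer ketalisation protects the methyl ketone at low temperature where the lactone carbonyl is inert, and it must precede step 6 because the free δ-keto ester would undergo Claisen cyclisation under base.

Step 6
Reactants: 11 (4R,6R)-6-[(benzyloxy)methyl]-4-[(2-methyl-1,3-dioxolan-2-yl)methyl]oxan-2-one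
Product: 12 methyl (3R,5R)-6-(benzyloxy)-5-hydroxy-3-[(2-methyl-1,3-dioxolan-2-yl)methyl]hexanoate
Conditions: K2CO3 (0.2 equiv), MeOH, 0 °C; crude product used at once
Reagents that add atoms: methanol, CO
Why: Carbonate-catalysed transesterification in methanol should open the δ-lactone to the hydroxy methyl ester, which is kept cold and silylated immediately because it can relactonise.

Step 7
Reactants: 12 methyl (3R,5R)-6-(benzyloxy)-5-hydroxy-3-[(2-methyl-1,3-dioxolan-2-yl)methyl]hexanoate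
Product: 13 methyl (3R,5R)-6-(benzyloxy)-5-[(tert-butyldimethylsilyl)oxy]-3-[(2-methyl-1,3-dioxolan-2-yl)methyl]hexanoate
Conditions: t-BuMe2SiCl, imidazole, DMF, rt
Reagents that add atoms: tert-butyldimethylsilyl chloride, CC(C)(C)[Si](C)(C)Cl
Why: Standard silylation of the secondary alcohol installs the C1 protecting group that keeps this oxygen out of the later lactone and prevents chelation in step 11.

Step 8
Reactants: 13 methyl (3R,5R)-6-(benzyloxy)-5-[(tert-butyldimethylsilyl)oxy]-3-[(2-methyl-1,3-dioxolan-2-yl)methyl]hexanoate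
Product: 14 methyl (3R,5R)-5-[(tert-butyldimethylsilyl)oxy]-6-hydroxy-3-[(2-methyl-1,3-dioxolan-2-yl)methyl]hexanoate
Conditions: H2 (1 atm), Pd/C, EtOAc, rt
Reagents that add atoms: none
Why: Neutral hydrogenolysis of the benzyl ether should free the primary alcohol at a stage where no alkene is present and silyl ether, ketal and ester are inert.

Step 9
Reactants: 14 methyl (3R,5R)-5-[(tert-butyldimethylsilyl)oxy]-6-hydroxy-3-[(2-methyl-1,3-dioxolan-2-yl)methyl]hexanoate
Product: 15 methyl (3R,5R)-5-[(tert-butyldimethylsilyl)oxy]-3-[(2-methyl-1,3-dioxolan-2-yl)methyl]-6-oxohexanoate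
Conditions: Dess–Martin periodinane, pyridine, CH2Cl2, 0 °C → rt
Reagents that add atoms: none
Why: Dess–Martin oxidation under buffered, non-basic conditions should give the α-silyloxy aldehyde without epimerisation at C1, and it is used without storage.

Step 10
Reactants: 16 5-bromo-2-methylpent-2-ene; 17 propyne
Product: 20 (1Z)-1-iodo-2,6-dimethylhepta-1,5-diene, via homoprenylmagnesium bromide 18 (not isolated), via Z-alkenylcopper 19 (not isolated)
Conditions: 16, Mg, Et2O; CuBr·SMe2, Et2O/Me2S, −45 °C; 17, −25 °C; then I2, −60 → 0 °C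
Reagents that add atoms: iodine, [I][I]
Why: Syn carbocupration of propyne by the alkylcopper reagent places copper on the terminal carbon cis to the new chain, and iodinolysis with retention fixes the Z trisubstituted alkene that becomes C3=C4.

Step 11
Reactants: 15 methyl (3R,5R)-5-[(tert-butyldimethylsilyl)oxy]-3-[(2-methyl-1,3-dioxolan-2-yl)methyl]-6-oxohexanoate; 20 (1Z)-1-iodo-2,6-dimethylhepta-1,5-diene
Product: 23 methyl (3R,5R,6S,7Z)-5-[(tert-butyldimethylsilyl)oxy]-6-hydroxy-8,12-dimethyl-3-[(2-methyl-1,3-dioxolan-2-yl)methyl]trideca-7,11-dienoate, via Z-alkenyllithium 21 (not isolated), via Z-alkenylmagnesium bromide 22 (not isolated)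
Conditions: 20, t-BuLi (2 equiv), Et2O, −78 °C; MgBr2·OEt2; then 15, THF, −78 °C
Reagents that add atoms: none
Why: Iodine–lithium exchange with retention, transmetalation to magnesium and Felkin–Anh (non-chelated) addition anti to the C–OSi bond should give mainly the 5,6-anti carbinol (6S, ring C2), the aldehyde reacting far faster than the methyl ester at −78 °C.

Step 12
Reactants: 23 methyl (3R,5R,6S,7Z)-5-[(tert-butyldimethylsilyl)oxy]-6-hydroxy-8,12-dimethyl-3-[(2-methyl-1,3-dioxolan-2-yl)methyl]trideca-7,11-dienoate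
Product: 24 (3R,5R,6S,7Z)-5-[(tert-butyldimethylsilyl)oxy]-6-hydroxy-8,12-dimethyl-3-[(2-methyl-1,3-dioxolan-2-yl)methyl]trideca-7,11-dienoic acid
Conditions: LiOH, THF/MeOH/H2O, 0 °C → rt; then dilute HCl to pH 5 at 0 °C
Reagents that add atoms: lithium hydroxide, [Li+].[OH-]
Why: Saponification of the methyl ester is compatible with the silyl ether, ketal and allylic alcohol, and acidification only to pH 5 in the cold avoids ketal hydrolysis.

Step 13
Reactants: 24 (3R,5R,6S,7Z)-5-[(tert-butyldimethylsilyl)oxy]-6-hydroxy-8,12-dimethyl-3-[(2-methyl-1,3-dioxolan-2-yl)methyl]trideca-7,11-dienoic acid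
Product: 26 (4R,6R,7S)-6-[(tert-butyldimethylsilyl)oxy]-7-[(1Z)-2,6-dimethylhepta-1,5-dien-1-yl]-4-[(2-methyl-1,3-dioxolan-2-yl)methyl]oxepan-2-one, via mixed anhydride 25 (not isolated)
Conditions: 2,4,6-Cl3C6H2COCl, Et3N, THF, rt; then slow addition to DMAP, toluene, 80 °C (high dilution)
Reagents that add atoms: none
Why: Yamaguchi lactonisation through the mixed anhydride and DMAP acyl transfer under high dilution should close the seven-membered lactone by O-acylation of the C2 hydroxyl (7-exo-trig) with retention at C2.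

Step 14
Reactants: 26 (4R,6R,7S)-6-[(tert-butyldimethylsilyl)oxy]-7-[(1Z)-2,6-dimethylhepta-1,5-dien-1-yl]-4-[(2-methyl-1,3-dioxolan-2-yl)methyl]oxepan-2-one
Product: 29 (1S,2S,5R,7R)-5-[(tert-butyldimethylsilyl)oxy]-2-methyl-7-[(2-methyl-1,3-dioxolan-2-yl)methyl]-2-(4-methylpent-3-en-1-yl)cyclohept-3-ene-1-carboxylic acid, via silyl ketene acetal 27 (not isolated), via trimethylsilyl ester 28 (not isolated)
Conditions: LiN(iPr)2, Me3SiCl/Et3N, THF, −78 °C → rt; toluene, 100 °C; then MeOH/H2O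
Reagents that add atoms: none
Why: Deprotonation at C5 and in situ O-silylation give the cyclic silyl ketene acetal 27, in which C5=C(OSi)–O–C2–C3=C4 is a 1,5-diene; on heating a concerted [3,3] shift forms C5–C4, moves the alkene to C2=C3 and breaks C2–O, and hydrolysis of silyl ester 28 frees the acid. This is the Ireland–Claisen rearrangement of an alkenyl-substituted lactone, a known way to turn lactones into cycloalkene carboxylic acids. The cycloheptene closes by this sigmatropic C–C bond formation itself (no nucleophile–electrophile ring closure): the three-atom tether C6–C7–C1 links C5 to C2, so only a boat-like array is within reach and the new ring alkene is necessarily cis. C5 is set because the alkenyl group can reach the ketene acetal only on the lactone face on which C2 holds it, the face opposite the C6 side chain, which puts the carboxyl cis to that chain. C4 is set by the Z geometry of the alkene, which in the boat turns the methyl group to the side of the carboxyl and the 4-methylpent-3-enyl chain away from it. The step needs O-silylation ahead of enolate decomposition and a single transition-state topology; trapping with Me3SiCl at −78 °C provides the first, and the tether, the ring-fixed ketene-acetal geometry and the pseudo-equatorial C1 silyloxy group provide the second.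

Step 15
Reactants: 29 (1S,2S,5R,7R)-5-[(tert-butyldimethylsilyl)oxy]-2-methyl-7-[(2-methyl-1,3-dioxolan-2-yl)methyl]-2-(4-methylpent-3-en-1-yl)cyclohept-3-ene-1-carboxylic acid
Product: 30 [(1S,2S,5R,7R)-5-[(tert-butyldimethylsilyl)oxy]-2-methyl-7-[(2-methyl-1,3-dioxolan-2-yl)methyl]-2-(4-methylpent-3-en-1-yl)cyclohept-3-en-1-yl]methanol
Conditions: LiAlH4, THF, 0 °C → reflux
Reagents that add atoms: none
Why: LiAlH4 should reduce the hindered carboxylic acid to the primary alcohol without touching the silyl ether, the ketal or the isolated alkenes.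

Step 16
Reactants: 30 [(1S,2S,5R,7R)-5-[(tert-butyldimethylsilyl)oxy]-2-methyl-7-[(2-methyl-1,3-dioxolan-2-yl)methyl]-2-(4-methylpent-3-en-1-yl)cyclohept-3-en-1-yl]methanol
Product: 31 (1S,2S,5R,7R)-5-[(tert-butyldimethylsilyl)oxy]-2-methyl-7-[(2-methyl-1,3-dioxolan-2-yl)methyl]-2-(4-methylpent-3-en-1-yl)cyclohept-3-ene-1-carbaldehyde
Conditions: Dess–Martin periodinane, pyridine, CH2Cl2, 0 °C → rt
Reagents that add atoms: none
Why: Dess–Martin oxidation should give the neopentyl-type aldehyde under non-basic conditions that do not epimerise C5.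

Step 17
Reactants: 31 (1S,2S,5R,7R)-5-[(tert-butyldimethylsilyl)oxy]-2-methyl-7-[(2-methyl-1,3-dioxolan-2-yl)methyl]-2-(4-methylpent-3-en-1-yl)cyclohept-3-ene-1-carbaldehyde
Product: 32 tert-butyl{[(1R,4S,5R,6R)-5-ethynyl-4-methyl-6-[(2-methyl-1,3-dioxolan-2-yl)methyl]-4-(4-methylpent-3-en-1-yl)cyclohept-2-en-1-yl]oxy}dimethylsilane
Conditions: MeC(O)C(N2)P(O)(OMe)2, K2CO3, MeOH, 0 °C → rt
Reagents that add atoms: dimethyl (1-diazo-2-oxopropyl)phosphonate, CC(=O)C(=[N+]=[N-])P(=O)(OC)OC
Why: Ohira–Bestmann homologation converts the aldehyde into the terminal alkyne through the diazoalkene and a 1,2-shift of the alkylidene carbene, under carbonate conditions mild enough that C5 is expected to keep its configuration.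

Step 18
Reactants: 32 tert-butyl{[(1R,4S,5R,6R)-5-ethynyl-4-methyl-6-[(2-methyl-1,3-dioxolan-2-yl)methyl]-4-(4-methylpent-3-en-1-yl)cyclohept-2-en-1-yl]oxy}dimethylsilane
Product: 33 (1R,4S,5R,6R)-5-ethynyl-4-methyl-6-[(2-methyl-1,3-dioxolan-2-yl)methyl]-4-(4-methylpent-3-en-1-yl)cyclohept-2-en-1-ol
Conditions: Bu4NF, THF, rt → 40 °C
Reagents that add atoms: none
Why: Fluoride-mediated desilylation should free the allylic C1 alcohol while ketal, alkyne and alkenes are inert.

Step 19
Reactants: 33 (1R,4S,5R,6R)-5-ethynyl-4-methyl-6-[(2-methyl-1,3-dioxolan-2-yl)methyl]-4-(4-methylpent-3-en-1-yl)cyclohept-2-en-1-ol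
Product: 34 (4S,5R,6R)-5-ethynyl-4-methyl-6-[(2-methyl-1,3-dioxolan-2-yl)methyl]-4-(4-methylpent-3-en-1-yl)cyclohept-2-en-1-one
Conditions: Dess–Martin periodinane, pyridine, CH2Cl2, rt
Reagents that add atoms: none
Why: Dess–Martin oxidation of the allylic alcohol should give the cyclohept-2-enone and erases the spectator stereocentre at C1.

Step 20
Reactants: 34 (4S,5R,6R)-5-ethynyl-4-methyl-6-[(2-methyl-1,3-dioxolan-2-yl)methyl]-4-(4-methylpent-3-en-1-yl)cyclohept-2-en-1-one
Product: 35 (4R,5R,6R)-5-ethynyl-2-iodo-4-methyl-6-[(2-methyl-1,3-dioxolan-2-yl)methyl]-4-(4-methylpent-3-en-1-yl)cyclohept-2-en-1-one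
Conditions: I2, pyridine, CH2Cl2, 0 °C → rt
Reagents that add atoms: iodine, [I][I]
Why: α-Iodination of the enone with I2/pyridine proceeds by conjugate addition of pyridine, iodination of the enolate and elimination, a sequence that is known to work on enones with a quaternary γ-carbon (the change of the C4 descriptor is only a priority change).

Step 21
Reactants: 35 (4R,5R,6R)-5-ethynyl-2-iodo-4-methyl-6-[(2-methyl-1,3-dioxolan-2-yl)methyl]-4-(4-methylpent-3-en-1-yl)cyclohept-2-en-1-one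
Product: 36 (4S,5R,6R)-5-ethynyl-2-(hydroxymethyl)-4-methyl-6-[(2-methyl-1,3-dioxolan-2-yl)methyl]-4-(4-methylpent-3-en-1-yl)cyclohept-2-en-1-one
Conditions: Bu3SnCH2OH, Pd(PPh3)4 (cat.), 1,4-dioxane, 90 °C
Reagents that add atoms: (tributylstannyl)methanol, CCCC[Sn](CCCC)(CCCC)CO
Why: Stille coupling of the 2-iodoenone with the hydroxymethylstannane should install the C2 hydroxymethyl group directly, with no copper or amine present that could engage the terminal alkyne.

Step 22
Reactants: 36 (4S,5R,6R)-5-ethynyl-2-(hydroxymethyl)-4-methyl-6-[(2-methyl-1,3-dioxolan-2-yl)methyl]-4-(4-methylpent-3-en-1-yl)cyclohept-2-en-1-one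
Product: 37 (4S,5R,6S)-5-ethynyl-2-(hydroxymethyl)-4-methyl-4-(4-methylpent-3-en-1-yl)-6-(2-oxopropyl)cyclohept-2-en-1-one
Conditions: pyridinium p-toluenesulfonate, acetone/H2O, 50 °C
Reagents that add atoms: water, O
Why: Mild aqueous acid hydrolyses the dioxolane to the methyl ketone before the acid-sensitive enol ester is introduced (the C6 descriptor changes only through priorities).

Step 23
Reactants: 37 (4S,5R,6S)-5-ethynyl-2-(hydroxymethyl)-4-methyl-4-(4-methylpent-3-en-1-yl)-6-(2-oxopropyl)cyclohept-2-en-1-one; 38 3-methylbut-2-enoic acid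
Product: 39 (Z)-2-[(1R,2R,7S)-4-(hydroxymethyl)-2-methyl-2-(4-methylpent-3-en-1-yl)-5-oxo-7-(2-oxopropyl)cyclohept-3-en-1-yl]ethenyl 3-methylbut-2-enoate (CNP0415257.1)
Conditions: [RuCl2(p-cymene)]2 (cat.), P(4-ClC6H4)3, 4-(dimethylamino)pyridine (cat.), toluene, 60 °C
Reagents that add atoms: none
Why: Ruthenium-catalysed anti-Markovnikov addition of the carboxylic acid to the terminal alkyne through a ruthenium vinylidene, with the electron-poor phosphine/DMAP system, is known to give Z enol esters and should tolerate the ketones, alkenes and the free alcohol.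

**Compound list**

1 | (R)-benzyl glycidyl ether | c1ccccc1COC[C@H]1CO1 | starting material
2 | ethyl propiolate | CCOC(=O)C#C | starting material
3 | lithium ethyl propiolate (formed in the flask) | CCOC(=O)C#C[Li] | intermediate
4 | ethyl (5R)-6-(benzyloxy)-5-hydroxyhex-2-ynoate | CCOC(=O)C#CC[C@@H](O)COCc1ccccc1 | intermediate
5 | ethyl (2Z,5R)-6-(benzyloxy)-5-hydroxyhex-2-enoate (formed in the flask) | CCOC(=O)/C=C\C[C@@H](O)COCc1ccccc1 | intermediate
6 | (6R)-6-[(benzyloxy)methyl]-5,6-dihydro-2H-pyran-2-one | O=C1C=CC[C@H](COCc2ccccc2)O1 | intermediate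
7 | tert-butyl acetoacetate | CC(=O)CC(=O)OC(C)(C)C | starting material
8 | tert-butyl 2-[(2R,4S)-2-[(benzyloxy)methyl]-6-oxooxan-4-yl]-3-oxobutanoate (epimers at the acetoacetate carbon) | O=C1C[C@@H](C(C(C)=O)C(=O)OC(C)(C)C)C[C@H](COCc2ccccc2)O1 | intermediate
9 | 2-[(2R,4S)-2-[(benzyloxy)methyl]-6-oxooxan-4-yl]-3-oxobutanoic acid (formed in the flask) | O=C1C[C@@H](C(C(C)=O)C(=O)O)C[C@H](COCc2ccccc2)O1 | intermediate
10 | (4R,6R)-6-[(benzyloxy)methyl]-4-(2-oxopropyl)oxan-2-one | O=C1C[C@@H](CC(C)=O)C[C@H](COCc2ccccc2)O1 | intermediate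
11 | (4R,6R)-6-[(benzyloxy)methyl]-4-[(2-methyl-1,3-dioxolan-2-yl)methyl]oxan-2-one | O=C1C[C@@H](CC2(C)OCCO2)C[C@H](COCc3ccccc3)O1 | intermediate
12 | methyl (3R,5R)-6-(benzyloxy)-5-hydroxy-3-[(2-methyl-1,3-dioxolan-2-yl)methyl]hexanoate | COC(=O)C[C@@H](CC1(C)OCCO1)C[C@@H](O)COCc1ccccc1 | intermediate
13 | methyl (3R,5R)-6-(benzyloxy)-5-[(tert-butyldimethylsilyl)oxy]-3-[(2-methyl-1,3-dioxolan-2-yl)methyl]hexanoate | COC(=O)C[C@@H](CC1(C)OCCO1)C[C@@H](O[Si](C)(C)C(C)(C)C)COCc1ccccc1 | intermediate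
14 | methyl (3R,5R)-5-[(tert-butyldimethylsilyl)oxy]-6-hydroxy-3-[(2-methyl-1,3-dioxolan-2-yl)methyl]hexanoate | COC(=O)C[C@@H](CC1(C)OCCO1)C[C@@H](O[Si](C)(C)C(C)(C)C)CO | intermediate
15 | methyl (3R,5R)-5-[(tert-butyldimethylsilyl)oxy]-3-[(2-methyl-1,3-dioxolan-2-yl)methyl]-6-oxohexanoate | COC(=O)C[C@@H](CC1(C)OCCO1)C[C@@H](O[Si](C)(C)C(C)(C)C)C=O | intermediate
16 | 5-bromo-2-methylpent-2-ene | CC(C)=CCCBr | starting material
17 | propyne | CC#C | starting material
18 | (4-methylpent-3-en-1-yl)magnesium bromide (formed in the flask) | CC(C)=CCC[Mg]Br | intermediate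
19 | [(1Z)-2,6-dimethylhepta-1,5-dien-1-yl]copper (formed in the flask) | [Cu]/C=C(C)\CCC=C(C)C | intermediate
20 | (1Z)-1-iodo-2,6-dimethylhepta-1,5-diene | I/C=C(C)\CCC=C(C)C | intermediate
21 | [(1Z)-2,6-dimethylhepta-1,5-dien-1-yl]lithium (formed in the flask) | [Li]/C=C(C)\CCC=C(C)C | intermediate
22 | [(1Z)-2,6-dimethylhepta-1,5-dien-1-yl]magnesium bromide (formed in the flask) | Br[Mg]/C=C(C)\CCC=C(C)C | intermediate
23 | methyl (3R,5R,6S,7Z)-5-[(tert-butyldimethylsilyl)oxy]-6-hydroxy-8,12-dimethyl-3-[(2-methyl-1,3-dioxolan-2-yl)methyl]trideca-7,11-dienoate | COC(=O)C[C@@H](CC1(C)OCCO1)C[C@@H](O[Si](C)(C)C(C)(C)C)[C@@H](O)/C=C(C)\CCC=C(C)C | intermediate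
24 | (3R,5R,6S,7Z)-5-[(tert-butyldimethylsilyl)oxy]-6-hydroxy-8,12-dimethyl-3-[(2-methyl-1,3-dioxolan-2-yl)methyl]trideca-7,11-dienoic acid | OC(=O)C[C@@H](CC1(C)OCCO1)C[C@@H](O[Si](C)(C)C(C)(C)C)[C@@H](O)/C=C(C)\CCC=C(C)C | intermediate
25 | mixed anhydride of 24 with 2,4,6-trichlorobenzoic acid (formed in the flask) | O=C(OC(=O)C[C@@H](CC1(C)OCCO1)C[C@@H](O[Si](C)(C)C(C)(C)C)[C@@H](O)/C=C(C)\CCC=C(C)C)c1c(Cl)cc(Cl)cc1Cl | intermediate
26 | (4R,6R,7S)-6-[(tert-butyldimethylsilyl)oxy]-7-[(1Z)-2,6-dimethylhepta-1,5-dien-1-yl]-4-[(2-methyl-1,3-dioxolan-2-yl)methyl]oxepan-2-one | CC1(C[C@@H]2CC(=O)O[C@@H](/C=C(C)\CCC=C(C)C)[C@H](O[Si](C)(C)C(C)(C)C)C2)OCCO1 | intermediate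
27 | cyclic trimethylsilyl ketene acetal of 26, (2S,3R,5R)-configured 7-(trimethylsilyloxy)-2,3,4,5-tetrahydrooxepine (formed in the flask) | CC1(C[C@@H]2C=C(O[Si](C)(C)C)O[C@@H](/C=C(C)\CCC=C(C)C)[C@H](O[Si](C)(C)C(C)(C)C)C2)OCCO1 | intermediate
28 | trimethylsilyl ester of 29 (formed in the flask) | CC1(C[C@H]2C[C@@H](O[Si](C)(C)C(C)(C)C)C=C[C@](C)(CCC=C(C)C)[C@H]2C(=O)O[Si](C)(C)C)OCCO1 | intermediate
29 | (1S,2S,5R,7R)-5-[(tert-butyldimethylsilyl)oxy]-2-methyl-7-[(2-methyl-1,3-dioxolan-2-yl)methyl]-2-(4-methylpent-3-en-1-yl)cyclohept-3-ene-1-carboxylic acid | CC1(C[C@H]2C[C@@H](O[Si](C)(C)C(C)(C)C)C=C[C@](C)(CCC=C(C)C)[C@H]2C(=O)O)OCCO1 | intermediate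
30 | [(1S,2S,5R,7R)-5-[(tert-butyldimethylsilyl)oxy]-2-methyl-7-[(2-methyl-1,3-dioxolan-2-yl)methyl]-2-(4-methylpent-3-en-1-yl)cyclohept-3-en-1-yl]methanol | CC1(C[C@H]2C[C@@H](O[Si](C)(C)C(C)(C)C)C=C[C@](C)(CCC=C(C)C)[C@H]2CO)OCCO1 | intermediate
31 | (1S,2S,5R,7R)-5-[(tert-butyldimethylsilyl)oxy]-2-methyl-7-[(2-methyl-1,3-dioxolan-2-yl)methyl]-2-(4-methylpent-3-en-1-yl)cyclohept-3-ene-1-carbaldehyde | CC1(C[C@H]2C[C@@H](O[Si](C)(C)C(C)(C)C)C=C[C@](C)(CCC=C(C)C)[C@H]2C=O)OCCO1 | intermediate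
32 | tert-butyl{[(1R,4S,5R,6R)-5-ethynyl-4-methyl-6-[(2-methyl-1,3-dioxolan-2-yl)methyl]-4-(4-methylpent-3-en-1-yl)cyclohept-2-en-1-yl]oxy}dimethylsilane | CC1(C[C@H]2C[C@@H](O[Si](C)(C)C(C)(C)C)C=C[C@](C)(CCC=C(C)C)[C@H]2C#C)OCCO1 | intermediate
33 | (1R,4S,5R,6R)-5-ethynyl-4-methyl-6-[(2-methyl-1,3-dioxolan-2-yl)methyl]-4-(4-methylpent-3-en-1-yl)cyclohept-2-en-1-ol | CC1(C[C@H]2C[C@@H](O)C=C[C@](C)(CCC=C(C)C)[C@H]2C#C)OCCO1 | intermediate
34 | (4S,5R,6R)-5-ethynyl-4-methyl-6-[(2-methyl-1,3-dioxolan-2-yl)methyl]-4-(4-methylpent-3-en-1-yl)cyclohept-2-en-1-one | CC1(C[C@H]2CC(=O)C=C[C@](C)(CCC=C(C)C)[C@H]2C#C)OCCO1 | intermediate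
35 | (4R,5R,6R)-5-ethynyl-2-iodo-4-methyl-6-[(2-methyl-1,3-dioxolan-2-yl)methyl]-4-(4-methylpent-3-en-1-yl)cyclohept-2-en-1-one | CC1(C[C@H]2CC(=O)C(I)=C[C@](C)(CCC=C(C)C)[C@H]2C#C)OCCO1 | intermediate
36 | (4S,5R,6R)-5-ethynyl-2-(hydroxymethyl)-4-methyl-6-[(2-methyl-1,3-dioxolan-2-yl)methyl]-4-(4-methylpent-3-en-1-yl)cyclohept-2-en-1-one | CC1(C[C@H]2CC(=O)C(CO)=C[C@](C)(CCC=C(C)C)[C@H]2C#C)OCCO1 | intermediate
37 | (4S,5R,6S)-5-ethynyl-2-(hydroxymethyl)-4-methyl-4-(4-methylpent-3-en-1-yl)-6-(2-oxopropyl)cyclohept-2-en-1-one | CC(=O)C[C@H]1CC(=O)C(CO)=C[C@](C)(CCC=C(C)C)[C@H]1C#C | intermediate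
38 | 3-methylbut-2-enoic acid | CC(C)=CC(=O)O | starting material
39 | (Z)-2-[(1R,2R,7S)-4-(hydroxymethyl)-2-methyl-2-(4-methylpent-3-en-1-yl)-5-oxo-7-(2-oxopropyl)cyclohept-3-en-1-yl]ethenyl 3-methylbut-2-enoate (CNP0415257.1) | CC(=O)C[C@H]1CC(=O)C(CO)=C[C@](C)(CCC=C(C)C)[C@H]1/C=C\OC(=O)C=C(C)C | target

**Step count**

Total step count: 23. Longest linear sequence: 22 steps (steps 1–9 and 11–23; step 10 prepares the alkenyl iodide on a separate arm).

**Steps most likely to fail**

1. Step 14. The [3,3] shift has to build a quaternary carbon from a Z-trisubstituted alkene through a strained boat, so it may be slow enough for decomposition of the ketene acetal (reversion to lactone, fragmentation of the enolate) to compete. The fallback sets out from 15 and comes back at 29.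
   - Wittig methylenation of 15 (Ph3P=CH2, THF) should give methyl (3R,5R)-5-[(tert-butyldimethylsilyl)oxy]-3-[(2-methyl-1,3-dioxolan-2-yl)methyl]hept-6-enoate F1, and saponification the corresponding hept-6-enoic acid F2.
   - Esterification with geraniol (N,N′-dicyclohexylcarbodiimide, DMAP) gives the geranyl ester F3.
   - LiN(iPr)2/Me3SiCl in THF at −78 °C gives the (E)-trimethylsilyl ketene acetal F4. On warming it should rearrange through an open-chain chair, in which the E alkene with the E ketene acetal gives the same C4/C5 relationship that the Z alkene gives through the boat, to the silyl ester F5 and, after hydrolysis, the diene acid F6.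
   - Ring-closing metathesis of the two vinyl groups of F6 with RuCl2(PCy3)2(=CHPh), which leaves trisubstituted alkenes alone, closes C2=C3 and gives 29.
   - The cost is that the C5/C6 relationship is then under acyclic control only, so a separation of isomers at the acid stage must be expected.

2. Step 11. Facial selectivity in the addition to the α-silyloxy aldehyde may be modest, and some attack on the ester or silyl migration in the alkoxide is possible. The fallback sets out from 15 and 20 and comes back at 26. The 6R epimer that accompanies 23, methyl (3R,5R,6R,7Z)-5-[(tert-butyldimethylsilyl)oxy]-6-hydroxy-8,12-dimethyl-3-[(2-methyl-1,3-dioxolan-2-yl)methyl]trideca-7,11-dienoate F7, is not discarded. It is saponified to the (6R)-hydroxy acid F8, which is cyclised under Mitsunobu conditions (PPh3, diisopropyl azodicarboxylate, toluene, high dilution). The ring then closes by displacement at the carbinol carbon with inversion, so both epimers converge on lactone 26.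

3. Step 17. The aldehyde is flanked by a quaternary carbon and carries an epimerisable α-hydrogen at C5, so slow addition of the diazophosphonate anion may allow base-induced epimerisation in K2CO3/MeOH. The fallback sets out from 31 and comes back at 32. Corey–Fuchs olefination (CBr4, PPh3, CH2Cl2, 0 °C) under neutral conditions gives the 1,1-dibromoalkene, tert-butyl{[(1R,4S,5R,6R)-5-(2,2-dibromoethenyl)-4-methyl-6-[(2-methyl-1,3-dioxolan-2-yl)methyl]-4-(4-methylpent-3-en-1-yl)cyclohept-2-en-1-yl]oxy}dimethylsilane F9. n-BuLi (2 equiv, THF, −78 °C) converts it by bromine–lithium exchange and 1,2-shift into the lithium acetylide of 32 F10, and an aqueous quench gives 32.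

**Further compounds**

F1 | step 14 | methyl (3R,5R)-5-[(tert-butyldimethylsilyl)oxy]-3-[(2-methyl-1,3-dioxolan-2-yl)methyl]hept-6-enoate | COC(=O)C[C@@H](CC1(C)OCCO1)C[C@@H](O[Si](C)(C)C(C)(C)C)C=C
F2 | step 14 | (3R,5R)-5-[(tert-butyldimethylsilyl)oxy]-3-[(2-methyl-1,3-dioxolan-2-yl)methyl]hept-6-enoic acid | OC(=O)C[C@@H](CC1(C)OCCO1)C[C@@H](O[Si](C)(C)C(C)(C)C)C=C
F3 | step 14 | (2E)-3,7-dimethylocta-2,6-dien-1-yl (3R,5R)-5-[(tert-butyldimethylsilyl)oxy]-3-[(2-methyl-1,3-dioxolan-2-yl)methyl]hept-6-enoate | CC(C)=CCC/C(C)=C/COC(=O)C[C@@H](CC1(C)OCCO1)C[C@@H](O[Si](C)(C)C(C)(C)C)C=C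
F4 | step 14 | (E)-trimethylsilyl ketene acetal of F3 | CC(C)=CCC/C(C)=C/CO/C(O[Si](C)(C)C)=C\[C@@H](CC1(C)OCCO1)C[C@@H](O[Si](C)(C)C(C)(C)C)C=C
F5 | step 14 | trimethylsilyl ester of F6 | C[Si](C)(C)OC(=O)[C@H]([C@@](C)(CCC=C(C)C)C=C)[C@@H](CC1(C)OCCO1)C[C@@H](O[Si](C)(C)C(C)(C)C)C=C
F6 | step 14 | (2S,3R,5R)-5-[(tert-butyldimethylsilyl)oxy]-2-[(3S)-3,7-dimethylocta-1,6-dien-3-yl]-3-[(2-methyl-1,3-dioxolan-2-yl)methyl]hept-6-enoic acid | OC(=O)[C@H]([C@@](C)(CCC=C(C)C)C=C)[C@@H](CC1(C)OCCO1)C[C@@H](O[Si](C)(C)C(C)(C)C)C=C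
F7 | step 11 | methyl (3R,5R,6R,7Z)-5-[(tert-butyldimethylsilyl)oxy]-6-hydroxy-8,12-dimethyl-3-[(2-methyl-1,3-dioxolan-2-yl)methyl]trideca-7,11-dienoate | COC(=O)C[C@@H](CC1(C)OCCO1)C[C@@H](O[Si](C)(C)C(C)(C)C)[C@H](O)/C=C(C)\CCC=C(C)C
F8 | step 11 | (3R,5R,6R,7Z)-5-[(tert-butyldimethylsilyl)oxy]-6-hydroxy-8,12-dimethyl-3-[(2-methyl-1,3-dioxolan-2-yl)methyl]trideca-7,11-dienoic acid | OC(=O)C[C@@H](CC1(C)OCCO1)C[C@@H](O[Si](C)(C)C(C)(C)C)[C@H](O)/C=C(C)\CCC=C(C)C
F9 | step 17 | tert-butyl{[(1R,4S,5R,6R)-5-(2,2-dibromoethenyl)-4-methyl-6-[(2-methyl-1,3-dioxolan-2-yl)methyl]-4-(4-methylpent-3-en-1-yl)cyclohept-2-en-1-yl]oxy}dimethylsilane | CC1(C[C@H]2C[C@@H](O[Si](C)(C)C(C)(C)C)C=C[C@](C)(CCC=C(C)C)[C@H]2C=C(Br)Br)OCCO1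
F10 | step 17 | lithium acetylide of 32 | CC1(C[C@H]2C[C@@H](O[Si](C)(C)C(C)(C)C)C=C[C@](C)(CCC=C(C)C)[C@H]2C#C[Li])OCCO1
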